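## The problem

The target 21 is a 7,9'-epoxylignan of the lariciresinol type. Its tetrahydrofuran (O1, C2–C5) carries a guaiacyl group on C2, the caffeoylated hydroxymethyl carbon C9 on C3 and a 4-hydroxy-3-methoxybenzyl group (benzylic carbon C7') on C4, in the (2R,3S,4S) configuration. The three stereocentres are contiguous: the C2 aryl group is trans to C9, while C9 and C7' are cis, and this cis pair on neighbouring ring carbons is the one that equilibrating chemistry will not deliver. C2 is the natural source of asymmetry, since it can be secured as a resolved benzylic carbinol and can send an incoming group to the opposite face of C3; C4 is out of its direct reach and needs a relay through C3. The molecule tolerates little. The C2–O1 bond is a para-oxygenated benzylic ether that ionises in acid (epimerisation, Friedel–Crafts closure to an aryltetralin) and is open to hydrogenolysis. The caffeate is a reducible, radical-accepting, base-labile cinnamate with an oxidisable catechol, so four phenols must be unmasked without acid and the cinnamate alkene must be absent whenever reducing conditions are used. The feature that opens the route is that C9 and C7' are 1,4-related across the C3–C4 bond on the same face, and that C7' is a bare methylene in the target. A hydroxyl placed on C7' for a time can hold a one-carbon unit on silicon, deliver it to C3 of a C3=C4 alkene whose C4 end is fully substituted, and then be deleted.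

## Retrosynthesis

**Cinnamate alkene (21 ⇒ 18 + 19).** The last bond cut is the Cα=Cβ bond of the caffeoyl group, not the ester C–O bond. 21 is traced through the arylidene half-ester 20 to the hydrogen malonate 18 and 3,4-dihydroxybenzaldehyde 19. Against acylation with an intact caffeoyl donor, this cut needs no protection of the catechol and keeps the cinnamate out of every radical and hydrogenation step. The forward reaction must be a mild, base-mediated, (E)-selective decarboxylative condensation.

**Benzyl groups and the C7' oxygen (18 ⇒ 17 ⇒ 16 ⇒ 15 ⇒ 13 + 14).** The three O–benzyl bonds of 17 are cut first. The C7'–H bond of 17 is then traced to the C7'–O bond of thionocarbonate 16 and carbinol 15, and the C9 ester to diol 13 and mono-benzyl malonate 14. A radical deoxygenation is chosen because ionic reduction would also open the C2–O1 ether and acid would close diol 13 to a furofuran. The malonate masks the primary hydroxyl during the deoxygenation and supplies two carbons of the final side chain. The forward steps must distinguish a primary from a hindered secondary benzylic hydroxyl.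

**Carbon–silicon bond (13 ⇒ 12).** The C9–O bond and the C7'–O–H bond are traced to the C9–Si and O–Si bonds of the cis-fused siloxane 12 (Tamao–Fleming oxidation). Fluoride and basic peroxide would strip aryl silyl ethers, so the phenols are carried as benzyl ethers from the start. This in turn is what forces the cinnamate to be built after hydrogenolysis.

**Key disconnection (12 ⇒ 11).** The C3–C9 bond and the C4–H bond are cut, giving the (bromomethyl)dimethylsilyl ether 11 of a 2-aryl-2,5-dihydrofuran. An untethered hydroxymethylation could not set C4, and a tether anchored anywhere else would not reach C3. 11 has one controlled stereocentre instead of three and one ring fewer. The forward step must close 6-endo, add anti to the C2 aryl group and take hydrogen at C4 to give the cis ring fusion.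

**Tether and ring (11 ⇒ 9 + 10; 9 ⇒ 8).** The Si–O bond leads to carbinol 9 and chlorosilane 10. The C3=C4 bond of 9 is cut by ring-closing metathesis to the acyclic diene 8, in which C2 is the only defined centre. Metathesis is preferred to an O1–C5 cyclisation because it places the alkene exactly where the radical needs it.

**C4–C7' bond (8 ⇒ 7 + 1).** The carbinol carbon is detached from the 1,1-disubstituted alkene, giving vinyl bromide 7 and aldehyde 1. Building the same unit from a Baylis–Hillman adduct would be slow with this electron-rich aldehyde and would need an orthogonal carbinol protecting group, an ester reduction and a bromination. Here the aldehyde that supplies C2 also supplies C7'. The coupling must tolerate a benzylic allylic ether, which points to a chromium-mediated addition.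

**Ether and stereocentre (7 ⇒ 5 + 6; 5 ⇒ 4 ⇒ 3 ⇒ 1 + 2).** The O1–C5 bond is cut to the (R)-carbinol 5 and 2,3-dibromopropene 6. 5 comes from acetate 4, the fast-reacting enantiomer in a lipase resolution of racemate 3, and 3 from aldehyde 1 and vinylmagnesium bromide 2. Basic etherification is required because the carbinol ionises easily.

## Roads not taken

**Alternative 1:** a three-component conjugate addition–aldol on a chiral butenolide.
- Cut: C4–C7' and C2–C3.
- Key step: the lithiated aryl dithiane A3 adds to the β-carbon of the menthyloxy butenolide A2 anti to the acetal substituent, and the enolate is trapped by the silylated aldehyde A4 to give the trans butanolide A1.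
- Merits: both skeletal bonds and the C3/C4 relationship arise in one convergent, auxiliary-controlled step. The trans lactone maps onto the required cis pair once the ring is switched from the lactone to the ether. The C5 hydroxyl closes the ring and leaves C9 free, so the two primary positions differentiate themselves. The route would probably be shorter than the chosen one by several steps.
- Weak points: the auxiliary in A2 belongs to the less accessible enantiomeric series of menthol. The tetrahydrofuran is closed by ionising the C2 carbinol next to an electron-rich arene, so C2 is set under thermodynamic control and the triol is exposed to aryltetralin formation. Aryl silyl ethers must survive LiAlH4 and Raney Ni desulfurisation.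
- Comparison: this road is better in convergence and step count. The chosen plan offers a C2 centre that is fixed from a resolved carbinol and never ionised, C3 and C4 set by kinetic relay in one event, and no auxiliary.

**Alternative 2:** an alkoxymethyl radical closure that inserts C5.
- Cut: C4–C5.
- Key step: the (phenylselanyl)methyl ether A6 gives an O–CH2 radical under Bu3SnH that adds 5-exo-dig to the alkyne and closes the 4-benzylidene tetrahydrofuran A5.
- Merits: this closure is faster and regiochemically safer than a 6-endo attack of a silylmethyl radical, and it tolerates all functionality present.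
- Weak points: the step creates no stereocentre. C2 and C3 must be installed beforehand as an anti pair in A6. C4 is left to a later hydrogenation of the benzylidene, where the C3 arm and the C2 aryl group shield opposite faces and the benzylic ring ether is at risk. The selenomethyl ether must be made on a hindered benzylic alkoxide.
- Comparison: the ring closure itself is more secure than in the chosen plan. The chosen plan needs only one stereocentre before its key step and creates C3 and C4 together with the C–C bond.

**Alternative 3:** a tethered oxocarbenium–enolate closure to a furofuranone.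
- Cut: C2–C3.
- Key step: the butanolide mixed acetal A8 is converted into its silyl ketene acetal, which attacks the tethered oxocarbenium ion at C2 (TMSOTf) and closes the cis-fused furofuranone A7.
- Merits: the cis fusion of a bicyclo[3.3.0] system is compulsory, so C3/C4 is as secure as with the silicon tether. The C2 aryl group takes the exo position under ring control. Hydride opening of A7 leads to the same C9/C7' diol pattern as in 13, so the endgames coincide. Precedent for this closure in lignan chemistry is closer than for the chosen radical step.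
- Weak points: A8 needs two stereocentres (C4 and C7') made enantioselectively, one of which is later erased. The key step ionises a benzylic acetal next to electron-rich arenes.
- Comparison: step counts are similar, and A7 forms C2 under firmer control. The chosen plan needs a single stereocentre from a simple resolution and no control at C7'.

Key step: step 8

Remark on the chemistry: C7' is formed without control in step 5 and becomes a methylene group in step 12. Compounds 8, 9, 11, 12, 13, 15 and 16 are therefore carried as both C7' epimers and their SMILES leave this centre open. Compound 3 is the racemate.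

## Route

Step 1
Reactants: 1 4-(benzyloxy)-3-methoxybenzaldehyde; 2 vinylmagnesium bromide
Product: 3 rac-1-[4-(benzyloxy)-3-methoxyphenyl]prop-2-en-1-ol
Conditions: CH2=CHMgBr (1.2 equiv), THF, −78 → 0 °C; aq. NH4Cl
Reagents that add atoms: none
Why: Grignard 1,2-addition to the aryl aldehyde; the carbinol centre (lignan C2) forms racemic and is resolved in step 2.

Step 2
Reactants: 3 rac-1-[4-(benzyloxy)-3-methoxyphenyl]prop-2-en-1-ol
Product: 4 (1R)-1-[4-(benzyloxy)-3-methoxyphenyl]prop-2-en-1-yl acetate
Conditions: Novozym 435 (immobilised Candida antarctica lipase B), vinyl acetate (3 equiv), MTBE, 30 °C, stopped just short of half conversion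
Reagents that add atoms: vinyl acetate, CC(=O)OC=C
Why: Lipase-catalysed kinetic resolution by irreversible transesterification; with aryl as the large and vinyl as the medium substituent the enzyme should acylate the (R)-alcohol, so the C2 configuration of the target is selected here, and stopping before half conversion keeps the acetate enantiopure.

Step 3
Reactants: 4 (1R)-1-[4-(benzyloxy)-3-methoxyphenyl]prop-2-en-1-yl acetate
Product: 5 (1R)-1-[4-(benzyloxy)-3-methoxyphenyl]prop-2-en-1-ol
Conditions: K2CO3 (0.2 equiv), MeOH, 0 °C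
Reagents that add atoms: none
Why: Base-catalysed transesterification cleaves the acyl–oxygen bond, so the benzylic C–O bond and its configuration are untouched; brief cold treatment avoids solvolysis of the allylic acetate.

Step 4
Reactants: 5 (1R)-1-[4-(benzyloxy)-3-methoxyphenyl]prop-2-en-1-ol; 6 2,3-dibromoprop-1-ene
Product: 7 1-(benzyloxy)-4-{(1R)-1-[(2-bromoprop-2-en-1-yl)oxy]prop-2-en-1-yl}-2-methoxybenzene
Conditions: NaH (1.2 equiv), THF, 0 °C; then 6 (1.5 equiv), Bu4NI (cat.), 0 °C → rt
Reagents that add atoms: none
Why: Williamson ether synthesis; the alkoxide displaces the allylic bromide by SN2 while the vinylic bromide is inert, and the basic medium never ionises the benzylic centre.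

Step 5
Reactants: 7 1-(benzyloxy)-4-{(1R)-1-[(2-bromoprop-2-en-1-yl)oxy]prop-2-en-1-yl}-2-methoxybenzene; 1 4-(benzyloxy)-3-methoxybenzaldehyde
Product: 8 1-[4-(benzyloxy)-3-methoxyphenyl]-2-[({(1R)-1-[4-(benzyloxy)-3-methoxyphenyl]prop-2-en-1-yl}oxy)methyl]prop-2-en-1-ol (both C7' epimers)
Conditions: CrCl2 (4 equiv), NiCl2 (2 mol%), DMF, rt; aq. work-up
Reagents that add atoms: none
Why: Nozaki–Hiyama–Kishi coupling; nickel-catalysed activation of the vinylic C–Br bond and transfer to chromium give a vinylchromium species that adds only to the aldehyde and tolerates the benzylic allylic ether. C7' forms without control, which is acceptable because this centre is later removed.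

Step 6
Reactants: 8 1-[4-(benzyloxy)-3-methoxyphenyl]-2-[({(1R)-1-[4-(benzyloxy)-3-methoxyphenyl]prop-2-en-1-yl}oxy)methyl]prop-2-en-1-ol
Product: 9 [4-(benzyloxy)-3-methoxyphenyl]{(5R)-5-[4-(benzyloxy)-3-methoxyphenyl]-2,5-dihydrofuran-3-yl}methanol (both C7' epimers; the 5R carbon is lignan C2)
Conditions: second-generation Grubbs catalyst (H2IMes)(PCy3)Cl2Ru=CHPh (5 mol%), CH2Cl2 (0.01 M), 40 °C
Reagents that add atoms: none
Why: Ring-closing metathesis of the monosubstituted and the 1,1-disubstituted alkene closes the five-membered ring with loss of ethene and places the alkene at C3=C4; the ruthenium carbene tolerates the free carbinol and the benzyl ethers, and C2 is not involved.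

Step 7
Reactants: 9 [4-(benzyloxy)-3-methoxyphenyl]{(5R)-5-[4-(benzyloxy)-3-methoxyphenyl]-2,5-dihydrofuran-3-yl}methanol; 10 (bromomethyl)chlorodimethylsilane
Product: 11 {[4-(benzyloxy)-3-methoxyphenyl]{(5R)-5-[4-(benzyloxy)-3-methoxyphenyl]-2,5-dihydrofuran-3-yl}methoxy}(bromomethyl)dimethylsilane (both C7' epimers)
Conditions: 10 (1.2 equiv), imidazole (1.5 equiv), CH2Cl2, 0 °C; short pad of Et3N-deactivated silica, used at once
Reagents that add atoms: none
Why: Imidazole-mediated silylation of the secondary alcohol installs the temporary silicon tether; the hydrolytically labile ether is not stored.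

Step 8
Reactants: 11 {[4-(benzyloxy)-3-methoxyphenyl]{(5R)-5-[4-(benzyloxy)-3-methoxyphenyl]-2,5-dihydrofuran-3-yl}methoxy}(bromomethyl)dimethylsilane
Product: 12 (4aR,5R,7aS)-1,5-bis[4-(benzyloxy)-3-methoxyphenyl]-3,3-dimethylhexahydro-1H-furo[3,4-d][1,2]oxasiline (cis-fused; lignan C2 R, C3 R, C4 S; C3–CH2Si trans to the C2 aryl group and cis to C7'; both C7' epimers)
Conditions: Bu3SnH (1.3 equiv, added over 6 h by syringe pump), AIBN (0.2 equiv), benzene (0.01 M), 80 °C
Reagents that add atoms: none
Why: This is a Nishiyama–Stork radical cyclisation of a (bromomethyl)dimethylsilyl ether in its 6-endo mode, the closest known reaction type being the 6-endo closure of such ethers of 2-substituted allylic alcohols. The stannyl radical abstracts bromine to give a silylmethyl radical (C9) held on the C7' oxygen. Closure at C4 (5-exo) would create a quaternary spiro centre and is further disfavoured by the long Si–C and Si–O bonds, so the radical adds to C3 in a 6-endo-trig closure that forms the oxasilinane ring and the C3–C9 bond. The C4–C7' bond can rotate to present the tether to either face and the C2 aryl group blocks one of them, so C9 enters C3 trans to the aryl group (C2 controls C3). The tertiary C4 radical then takes hydrogen from Bu3SnH on the convex face, away from the new C3–C9 bond, which gives the cis-fused bicycle and places C7' cis to C9 (C3 and the tether control C4). The step needs cyclisation to outrun direct reduction of the C–Br bond, which slow stannane addition at high dilution secures, and it needs 6-endo regioselectivity, which the fully substituted C4 secures. Both C7' epimers are expected to close in the same sense, because that centre only decides whether its aryl group sits pseudo-equatorial or pseudo-axial on the new ring.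

Step 9
Reactants: 12 (4aR,5R,7aS)-1,5-bis[4-(benzyloxy)-3-methoxyphenyl]-3,3-dimethylhexahydro-1H-furo[3,4-d][1,2]oxasiline
Product: 13 {(2R,3S,4S)-2-[4-(benzyloxy)-3-methoxyphenyl]-4-{[4-(benzyloxy)-3-methoxyphenyl](hydroxy)methyl}oxolan-3-yl}methanol (both C7' epimers)
Conditions: 30% aq. H2O2, KF, KHCO3, THF/MeOH (1:1), rt → 40 °C
Reagents that add atoms: hydrogen peroxide, OO
Why: Tamao–Fleming oxidation; activated peroxide converts the C9–Si bond into C9–OH and the Si–O bond is hydrolysed to free the C7' hydroxyl. Benzyl ethers are inert, and the basic medium avoids acid-promoted closure of the diol to a furofuran.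

Step 10
Reactants: 13 {(2R,3S,4S)-2-[4-(benzyloxy)-3-methoxyphenyl]-4-{[4-(benzyloxy)-3-methoxyphenyl](hydroxy)methyl}oxolan-3-yl}methanol; 14 3-(benzyloxy)-3-oxopropanoic acid (mono-benzyl malonate)
Product: 15 benzyl {(2R,3S,4S)-2-[4-(benzyloxy)-3-methoxyphenyl]-4-{[4-(benzyloxy)-3-methoxyphenyl](hydroxy)methyl}oxolan-3-yl}methyl propanedioate (both C7' epimers)
Conditions: 14 (1.05 equiv), EDC·HCl, DMAP (cat.), CH2Cl2, −20 → 0 °C
Reagents that add atoms: none
Why: Steglich esterification; the primary C9 hydroxyl is acylated in preference to the hindered secondary benzylic C7' hydroxyl at low temperature with one equivalent of acid. The malonate masks C9–OH for the deoxygenation and carries two carbons of the future cinnamate.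

Step 11
Reactants: 15 benzyl {(2R,3S,4S)-2-[4-(benzyloxy)-3-methoxyphenyl]-4-{[4-(benzyloxy)-3-methoxyphenyl](hydroxy)methyl}oxolan-3-yl}methyl propanedioate
Product: 16 benzyl {(2R,3S,4S)-2-[4-(benzyloxy)-3-methoxyphenyl]-4-{[4-(benzyloxy)-3-methoxyphenyl][(phenoxycarbonothioyl)oxy]methyl}oxolan-3-yl}methyl propanedioate (both C7' epimers)
Conditions: PhOC(S)Cl (1.5 equiv), pyridine, DMAP (cat.), CH2Cl2, 0 °C → rt
Reagents that add atoms: O-phenyl chlorothionoformate, S=C(Cl)Oc1ccccc1
Why: DMAP-catalysed thioacylation of the remaining secondary alcohol gives the Barton–McCombie substrate under mild base that leaves the malonate methylene and both esters alone.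

Step 12
Reactants: 16 benzyl {(2R,3S,4S)-2-[4-(benzyloxy)-3-methoxyphenyl]-4-{[4-(benzyloxy)-3-methoxyphenyl][(phenoxycarbonothioyl)oxy]methyl}oxolan-3-yl}methyl propanedioate
Product: 17 benzyl {(2R,3S,4S)-2-[4-(benzyloxy)-3-methoxyphenyl]-4-[4-(benzyloxy)-3-methoxybenzyl]oxolan-3-yl}methyl propanedioate
Conditions: Bu3SnH (2 equiv), AIBN (cat.), toluene, 90 °C
Reagents that add atoms: none
Why: Barton–McCombie deoxygenation; the stannyl radical adds to the thiocarbonyl sulfur, β-scission releases a benzylic C7' radical and hydrogen transfer gives the methylene group. Unlike ionic reduction this leaves the C2–O1 benzylic ether intact, and both C7' epimers converge on one compound.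

Step 13
Reactants: 17 benzyl {(2R,3S,4S)-2-[4-(benzyloxy)-3-methoxyphenyl]-4-[4-(benzyloxy)-3-methoxybenzyl]oxolan-3-yl}methyl propanedioate
Product: 18 3-{[(2R,3S,4S)-4-(4-hydroxy-3-methoxybenzyl)-2-(4-hydroxy-3-methoxyphenyl)oxolan-3-yl]methoxy}-3-oxopropanoic acid
Conditions: H2 (1 atm), 10% Pd/C, EtOAc/EtOH, rt, stopped on full debenzylation
Reagents that add atoms: none
Why: Catalytic hydrogenolysis cleaves the two aryl benzyl ethers and the benzyl ester under neutral conditions, under which the dialkyl benzylic ether C2–O1 of the ring reacts much more slowly; no reducible alkene is present at this stage.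

Step 14
Reactants: 18 3-{[(2R,3S,4S)-4-(4-hydroxy-3-methoxybenzyl)-2-(4-hydroxy-3-methoxyphenyl)oxolan-3-yl]methoxy}-3-oxopropanoic acid; 19 3,4-dihydroxybenzaldehyde
Product: 21 [(2R,3S,4S)-4-(4-hydroxy-3-methoxybenzyl)-2-(4-hydroxy-3-methoxyphenyl)oxolan-3-yl]methyl (2E)-3-(3,4-dihydroxyphenyl)prop-2-enoate (target), via arylidenemalonic acid monoester 20 (not isolated)
Conditions: 19 (1.2 equiv), pyridine, piperidine (0.2 equiv), 50 °C, argon
Reagents that add atoms: none
Why: Knoevenagel–Doebner condensation of a malonic acid half-ester with an aromatic aldehyde; amine-mediated condensation gives 20, which loses CO2 in pyridine to the thermodynamically favoured (E)-cinnamate. No phenol protection is needed and the finished molecule sees neither acid nor reductant.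

## Compound list

1 | 4-(benzyloxy)-3-methoxybenzaldehyde | O=Cc1ccc(OCc2ccccc2)c(OC)c1 | starting material
2 | vinylmagnesium bromide | C=C[Mg]Br | starting material
3 | rac-1-[4-(benzyloxy)-3-methoxyphenyl]prop-2-en-1-ol | C=CC(O)c1ccc(OCc2ccccc2)c(OC)c1 | intermediate
4 | (1R)-1-[4-(benzyloxy)-3-methoxyphenyl]prop-2-en-1-yl acetate | C=C[C@@H](OC(C)=O)c1ccc(OCc2ccccc2)c(OC)c1 | intermediate
5 | (1R)-1-[4-(benzyloxy)-3-methoxyphenyl]prop-2-en-1-ol | C=C[C@@H](O)c1ccc(OCc2ccccc2)c(OC)c1 | intermediate
6 | 2,3-dibromoprop-1-ene | C=C(Br)CBr | starting material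
7 | 1-(benzyloxy)-4-{(1R)-1-[(2-bromoprop-2-en-1-yl)oxy]prop-2-en-1-yl}-2-methoxybenzene | C=C[C@@H](OCC(Br)=C)c1ccc(OCc2ccccc2)c(OC)c1 | intermediate
8 | 1-[4-(benzyloxy)-3-methoxyphenyl]-2-[({(1R)-1-[4-(benzyloxy)-3-methoxyphenyl]prop-2-en-1-yl}oxy)methyl]prop-2-en-1-ol (C7' epimers) | C=C[C@@H](OCC(=C)C(O)c1ccc(OCc2ccccc2)c(OC)c1)c1ccc(OCc2ccccc2)c(OC)c1 | intermediate
9 | [4-(benzyloxy)-3-methoxyphenyl]{(5R)-5-[4-(benzyloxy)-3-methoxyphenyl]-2,5-dihydrofuran-3-yl}methanol (C7' epimers) | OC(c1ccc(OCc2ccccc2)c(OC)c1)C1=C[C@H](c2ccc(OCc3ccccc3)c(OC)c2)OC1 | intermediate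
10 | (bromomethyl)chlorodimethylsilane | C[Si](C)(Cl)CBr | starting material
11 | {[4-(benzyloxy)-3-methoxyphenyl]{(5R)-5-[4-(benzyloxy)-3-methoxyphenyl]-2,5-dihydrofuran-3-yl}methoxy}(bromomethyl)dimethylsilane (C7' epimers) | BrC[Si](C)(C)OC(c1ccc(OCc2ccccc2)c(OC)c1)C1=C[C@H](c2ccc(OCc3ccccc3)c(OC)c2)OC1 | intermediate
12 | (4aR,5R,7aS)-1,5-bis[4-(benzyloxy)-3-methoxyphenyl]-3,3-dimethylhexahydro-1H-furo[3,4-d][1,2]oxasiline, cis-fused (C7' epimers) | COc1cc(C2O[Si](C)(C)C[C@H]3[C@H](c4ccc(OCc5ccccc5)c(OC)c4)OC[C@@H]23)ccc1OCc1ccccc1 | intermediate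
13 | {(2R,3S,4S)-2-[4-(benzyloxy)-3-methoxyphenyl]-4-{[4-(benzyloxy)-3-methoxyphenyl](hydroxy)methyl}oxolan-3-yl}methanol (C7' epimers) | COc1cc(C(O)[C@@H]2CO[C@@H](c3ccc(OCc4ccccc4)c(OC)c3)[C@@H]2CO)ccc1OCc1ccccc1 | intermediate
14 | 3-(benzyloxy)-3-oxopropanoic acid | O=C(O)CC(=O)OCc1ccccc1 | starting material
15 | benzyl {(2R,3S,4S)-2-[4-(benzyloxy)-3-methoxyphenyl]-4-{[4-(benzyloxy)-3-methoxyphenyl](hydroxy)methyl}oxolan-3-yl}methyl propanedioate (C7' epimers) | COc1cc(C(O)[C@@H]2CO[C@@H](c3ccc(OCc4ccccc4)c(OC)c3)[C@@H]2COC(=O)CC(=O)OCc2ccccc2)ccc1OCc1ccccc1 | intermediate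
16 | benzyl {(2R,3S,4S)-2-[4-(benzyloxy)-3-methoxyphenyl]-4-{[4-(benzyloxy)-3-methoxyphenyl][(phenoxycarbonothioyl)oxy]methyl}oxolan-3-yl}methyl propanedioate (C7' epimers) | COc1cc(C(OC(=S)Oc2ccccc2)[C@@H]2CO[C@@H](c3ccc(OCc4ccccc4)c(OC)c3)[C@@H]2COC(=O)CC(=O)OCc2ccccc2)ccc1OCc1ccccc1 | intermediate
17 | benzyl {(2R,3S,4S)-2-[4-(benzyloxy)-3-methoxyphenyl]-4-[4-(benzyloxy)-3-methoxybenzyl]oxolan-3-yl}methyl propanedioate | COc1cc(C[C@@H]2CO[C@@H](c3ccc(OCc4ccccc4)c(OC)c3)[C@@H]2COC(=O)CC(=O)OCc2ccccc2)ccc1OCc1ccccc1 | intermediate
18 | 3-{[(2R,3S,4S)-4-(4-hydroxy-3-methoxybenzyl)-2-(4-hydroxy-3-methoxyphenyl)oxolan-3-yl]methoxy}-3-oxopropanoic acid | COc1cc(C[C@@H]2CO[C@@H](c3ccc(O)c(OC)c3)[C@@H]2COC(=O)CC(=O)O)ccc1O | intermediate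
19 | 3,4-dihydroxybenzaldehyde | O=Cc1ccc(O)c(O)c1 | starting material
20 | 3-(3,4-dihydroxyphenyl)-2-({[(2R,3S,4S)-4-(4-hydroxy-3-methoxybenzyl)-2-(4-hydroxy-3-methoxyphenyl)oxolan-3-yl]methoxy}carbonyl)prop-2-enoic acid (alkene geometry unassigned; not isolated) | COc1cc(C[C@@H]2CO[C@@H](c3ccc(O)c(OC)c3)[C@@H]2COC(=O)C(=Cc2ccc(O)c(O)c2)C(=O)O)ccc1O | intermediate
21 | [(2R,3S,4S)-4-(4-hydroxy-3-methoxybenzyl)-2-(4-hydroxy-3-methoxyphenyl)oxolan-3-yl]methyl (2E)-3-(3,4-dihydroxyphenyl)prop-2-enoate | COc1cc(C[C@@H]2CO[C@@H](c3ccc(O)c(OC)c3)[C@@H]2COC(=O)/C=C/c2ccc(O)c(O)c2)ccc1O | target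

## Step count and risks

Total: 14 steps. Longest linear sequence: 14 steps from 1, which enters twice (steps 1 and 5).

**Step 8 (key step).** The 6-endo attack falls on a ring CH carbon and is slow, so the C–Br bond may be reduced before the ring closes. Closure may also go partly 5-exo to a spiro-oxasilolane. For one of the C7' epimers, hydrogen delivery to the C4 radical may lose its face preference and erode the cis fusion. The fallback replaces the radical by a sigmatropic shift; it sets out from 9 and comes back at 18. Alkylation of the C7' alkoxide of 9 (KH, Bu3SnCH2I, THF) would give the (tributylstannyl)methyl ether F1. Tin–lithium exchange (n-BuLi, THF, −78 °C) triggers a [2,3]-Wittig–Still rearrangement that moves the CH2O unit to C3 on the face away from the C2 aryl group and shifts the alkene to C4=C7', giving the 4-benzylidene alcohol F2. Steglich acylation with 14 gives the benzyl malonate F3. Hydrogenation over 10% Pd/C should then saturate the benzylidene from the face opposite the C3 arm, the usual outcome for 4-benzylidene precursors of this lignan class, and remove the three benzyl groups to reach 18.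

**Step 5.** The vinyl–metal intermediate carries an allylic ether oxygen on the neighbouring carbon and may lose it by β-alkoxide elimination; activation of the vinylic bromide may also be sluggish. The fallback sets out from 5 and comes back at 9, bypassing 7 and 8. Alkylation of the alkoxide of 5 with methyl 2-(bromomethyl)prop-2-enoate (NaH, THF) gives the acrylate ether F4. Ring-closing metathesis with the second-generation Grubbs catalyst gives the dihydrofuran ester F5. DIBAL-H reduction gives the allylic alcohol F6 and MnO2 oxidation the enal F7. Addition of the aryl Grignard reagent F8 (from 1-(benzyloxy)-4-bromo-2-methoxybenzene and Mg) at −78 °C gives 9.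

**Step 6.** Closure onto a hindered 1,1-disubstituted alkene bearing a free, doubly activated carbinol may be slow. Ruthenium hydride species may then isomerise the carbinol to a ketone or move the ring alkene towards the oxygen. The fallback sets out from 8 and comes back at 9. Dess–Martin oxidation of 8 gives the dienone F9, whose electron-poor alkene carries no free hydroxyl and should close by metathesis to the cyclic enone F10. Luche reduction (NaBH4, CeCl3·7H2O, MeOH, −78 °C) returns 9.

**Step 14.** Condensation of the polyphenolic half-ester may be slow, and prolonged warm base invites aminolysis of the ester by piperidine and oxidative darkening of the catechol. The fallback attaches the intact acyl group; it sets out from 17 and comes back at 21. Methanolysis of the malonate (K2CO3, MeOH) gives the dibenzyl ether F11. Hydrogenolysis (H2, 10% Pd/C) gives (2R,3S,4S)-lariciresinol F12. Mitsunobu esterification with (E)-caffeic acid (PPh3, diisopropyl azodicarboxylate, THF), which acylates aliphatic hydroxyls in preference to phenols, then gives 21.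

Further compounds
F1 | step 8 | tributyl({[4-(benzyloxy)-3-methoxyphenyl]{(5R)-5-[4-(benzyloxy)-3-methoxyphenyl]-2,5-dihydrofuran-3-yl}methoxy}methyl)stannane (C7' epimers) | CCCC[Sn](CCCC)(CCCC)COC(c1ccc(OCc2ccccc2)c(OC)c1)C1=C[C@H](c2ccc(OCc3ccccc3)c(OC)c2)OC1
F2 | step 8 | {(2R,3S)-2-[4-(benzyloxy)-3-methoxyphenyl]-4-[4-(benzyloxy)-3-methoxybenzylidene]oxolan-3-yl}methanol (alkene geometry unassigned) | COc1cc(C=C2CO[C@@H](c3ccc(OCc4ccccc4)c(OC)c3)[C@@H]2CO)ccc1OCc1ccccc1
F3 | step 8 | benzyl {(2R,3S)-2-[4-(benzyloxy)-3-methoxyphenyl]-4-[4-(benzyloxy)-3-methoxybenzylidene]oxolan-3-yl}methyl propanedioate (alkene geometry unassigned) | COc1cc(C=C2CO[C@@H](c3ccc(OCc4ccccc4)c(OC)c3)[C@@H]2COC(=O)CC(=O)OCc2ccccc2)ccc1OCc1ccccc1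
F4 | step 5 | methyl 2-[({(1R)-1-[4-(benzyloxy)-3-methoxyphenyl]prop-2-en-1-yl}oxy)methyl]prop-2-enoate | C=C[C@@H](OCC(=C)C(=O)OC)c1ccc(OCc2ccccc2)c(OC)c1
F5 | step 5 | methyl (5R)-5-[4-(benzyloxy)-3-methoxyphenyl]-2,5-dihydrofuran-3-carboxylate | COC(=O)C1=C[C@H](c2ccc(OCc3ccccc3)c(OC)c2)OC1
F6 | step 5 | {(5R)-5-[4-(benzyloxy)-3-methoxyphenyl]-2,5-dihydrofuran-3-yl}methanol | OCC1=C[C@H](c2ccc(OCc3ccccc3)c(OC)c2)OC1
F7 | step 5 | (5R)-5-[4-(benzyloxy)-3-methoxyphenyl]-2,5-dihydrofuran-3-carbaldehyde | O=CC1=C[C@H](c2ccc(OCc3ccccc3)c(OC)c2)OC1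
F8 | step 5 | [4-(benzyloxy)-3-methoxyphenyl]magnesium bromide | COc1cc([Mg]Br)ccc1OCc1ccccc1
F9 | step 6 | 1-[4-(benzyloxy)-3-methoxyphenyl]-2-[({(1R)-1-[4-(benzyloxy)-3-methoxyphenyl]prop-2-en-1-yl}oxy)methyl]prop-2-en-1-one | C=C[C@@H](OCC(=C)C(=O)c1ccc(OCc2ccccc2)c(OC)c1)c1ccc(OCc2ccccc2)c(OC)c1
F10 | step 6 | [4-(benzyloxy)-3-methoxyphenyl]{(5R)-5-[4-(benzyloxy)-3-methoxyphenyl]-2,5-dihydrofuran-3-yl}methanone | O=C(c1ccc(OCc2ccccc2)c(OC)c1)C1=C[C@H](c2ccc(OCc3ccccc3)c(OC)c2)OC1
F11 | step 14 | {(2R,3S,4S)-2-[4-(benzyloxy)-3-methoxyphenyl]-4-[4-(benzyloxy)-3-methoxybenzyl]oxolan-3-yl}methanol | COc1cc(C[C@@H]2CO[C@@H](c3ccc(OCc4ccccc4)c(OC)c3)[C@@H]2CO)ccc1OCc1ccccc1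
F12 | step 14 | (2R,3S,4S)-lariciresinol, 4-[(2R,3S,4S)-4-(4-hydroxy-3-methoxybenzyl)-3-(hydroxymethyl)oxolan-2-yl]-2-methoxyphenol | COc1cc(C[C@@H]2CO[C@@H](c3ccc(O)c(OC)c3)[C@@H]2CO)ccc1O
A1 | alternative 1 | trans-3-{[4-(tert-butyldimethylsilyloxy)-3-methoxyphenyl](hydroxy)methyl}-4-{2-[4-(tert-butyldimethylsilyloxy)-3-methoxyphenyl]-1,3-dithian-2-yl}-5-(d-menthyloxy)oxolan-2-one (carbinol carbon unassigned) | O=C1O[C@H](O[C@H]2C[C@@H](C)CC[C@@H]2C(C)C)[C@@H](C2(c3ccc(O[Si](C)(C)C(C)(C)C)c(OC)c3)SCCCS2)[C@@H]1C(O)c1ccc(O[Si](C)(C)C(C)(C)C)c(OC)c1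
A2 | alternative 1 | (5S)-5-(d-menthyloxy)furan-2(5H)-one | O=C1C=C[C@@H](O[C@H]2C[C@@H](C)CC[C@@H]2C(C)C)O1
A3 | alternative 1 | 2-{4-[(tert-butyldimethylsilyl)oxy]-3-methoxyphenyl}-1,3-dithiane | COc1cc(C2SCCCS2)ccc1O[Si](C)(C)C(C)(C)C
A4 | alternative 1 | 4-[(tert-butyldimethylsilyl)oxy]-3-methoxybenzaldehyde | COc1cc(C=O)ccc1O[Si](C)(C)C(C)(C)C
A5 | alternative 2 | (2R,3S)-3-{[(tert-butyldimethylsilyl)oxy]methyl}-2-{4-[(tert-butyldimethylsilyl)oxy]-3-methoxyphenyl}-4-{4-[(tert-butyldimethylsilyl)oxy]-3-methoxybenzylidene}oxolane (alkene geometry unassigned) | COc1cc(C=C2CO[C@@H](c3ccc(O[Si](C)(C)C(C)(C)C)c(OC)c3)[C@@H]2CO[Si](C)(C)C(C)(C)C)ccc1O[Si](C)(C)C(C)(C)C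
A6 | alternative 2 | (phenylselanyl)methyl ether of (1R,2S)-1,4-bis{4-[(tert-butyldimethylsilyl)oxy]-3-methoxyphenyl}-2-{[(tert-butyldimethylsilyl)oxy]methyl}but-3-yn-1-ol | COc1cc(C#C[C@@H](CO[Si](C)(C)C(C)(C)C)[C@@H](OC[Se]c2ccccc2)c2ccc(O[Si](C)(C)C(C)(C)C)c(OC)c2)ccc1O[Si](C)(C)C(C)(C)C
A7 | alternative 3 | cis-fused 3,6-bis{4-[(tert-butyldimethylsilyl)oxy]-3-methoxyphenyl}tetrahydro-1H,3H-furo[3,4-c]furan-1-one | COc1cc([C@@H]2OC(=O)[C@H]3[C@H](c4ccc(O[Si](C)(C)C(C)(C)C)c(OC)c4)OC[C@@H]23)ccc1O[Si](C)(C)C(C)(C)C
A8 | alternative 3 | trans-5-{4-[(tert-butyldimethylsilyl)oxy]-3-methoxyphenyl}-4-{[{4-[(tert-butyldimethylsilyl)oxy]-3-methoxyphenyl}(methoxy)methoxy]methyl}oxolan-2-one (acetal carbon unassigned) | COc1cc([C@@H]2OC(=O)C[C@H]2COC(OC)c2ccc(O[Si](C)(C)C(C)(C)C)c(OC)c2)ccc1O[Si](C)(C)C(C)(C)C
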